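The route rests on the γ,δ-unsaturated ester hidden in ring A, C18(=O)–C4–C5–C10=C1. Ester 13 ties racemic 2-methylhex-5-enoic acid to a ring-B cyclohexenyl carbinol through the carbinol oxygen. In one flask an Ireland–Claisen rearrangement forges C4–C5 (C4 and C5 set through a chair transition state and chirality transfer from the carbinol carbon). Ring-closing metathesis of the new ethylidene with the pendant vinyl group then makes C1=C10 and ring A, and the carbinol carbon leaves in propene. C8 comes from one copper-catalysed conjugate addition, C9 follows by substrate control, and the carbinol centre is set by CBS reduction.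

Key step: step 10

Remark: halimane numbering is used (C4 = quaternary carbon bearing the ester carbon C18, C5 = ring-fusion CH, C1=C10 = ring-A alkene, C8 = CHMe, C9 = quaternary carbon bearing the side chain C11–C15; ring A = cyclohexene, ring B = cyclohexane), and racemic 2-methylhex-5-enoic acid is taken as a catalogue compound.

Step 1
Reactants: 1 2-methylcyclohex-2-en-1-one
Product: 3 trimethyl{[(3R)-2,3-dimethylcyclohex-1-en-1-yl]oxy}silane, via aluminium enolate 2 (not isolated)
Conditions: Me3Al, copper thiophene-2-carboxylate (monovalent copper, 2 mol%), chiral phosphoramidite ligand (4 mol%, enantiomer chosen for 3R), Et2O, −30 °C; then Me3SiOTf, THF, −30 → 0 °C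
Reagents that add atoms: trimethylaluminium, C[Al](C)C; trimethylsilyl trifluoromethanesulfonate, C[Si](C)(C)OS(=O)(=O)C(F)(F)F
Why: Copper-catalysed asymmetric conjugate addition of a methyl group should set C8 under control of the chiral ligand, and O-silylation of the aluminium enolate should fix the tetrasubstituted enol ether regiochemistry.

Step 2
Reactants: 3 trimethyl{[(3R)-2,3-dimethylcyclohex-1-en-1-yl]oxy}silane
Product: 4 (2S,3R)-2,3-dimethyl-2-(3-oxobutyl)cyclohexan-1-one
Conditions: but-3-en-2-one, Tf2NH (5 mol%, gives Me3SiNTf2 in situ), CH2Cl2, −78 °C; 1 M HCl work-up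
Reagents that add atoms: but-3-en-2-one, CC(=O)C=C
Why: In this Mukaiyama–Michael addition the silyl-activated enone should be attacked by the enol ether carbon on the face opposite the neighbouring C8 methyl group, which sets quaternary C9 with the new chain trans to that methyl.

Step 3
Reactants: 4 (2S,3R)-2,3-dimethyl-2-(3-oxobutyl)cyclohexan-1-one
Product: 5 ethyl (2E)-5-[(1S,2R)-1,2-dimethyl-6-oxocyclohexyl]-3-methylpent-2-enoate
Conditions: (EtO)2P(O)CH2CO2Et, NaH, THF, 0 → 50 °C
Reagents that add atoms: triethyl phosphonoacetate, CCOC(=O)CP(=O)(OCC)OCC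
Why: Horner–Wadsworth–Emmons olefination should occur only at the unhindered methyl ketone (the ring ketone is flanked by the quaternary carbon) and should favour the E enoate, the minor Z isomer being removed by chromatography.

Step 4
Reactants: 5 ethyl (2E)-5-[(1S,2R)-1,2-dimethyl-6-oxocyclohexyl]-3-methylpent-2-enoate
Product: 6 ethyl (2E)-5-[(1S,6R)-1,6-dimethyl-2-{[(trifluoromethyl)sulfonyl]oxy}cyclohex-2-en-1-yl]-3-methylpent-2-enoate
Conditions: Tf2O, 2,6-di-tert-butyl-4-methylpyridine, CH2Cl2, 0 °C → rt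
Reagents that add atoms: trifluoromethanesulfonic anhydride, O=S(=O)(OS(=O)(=O)C(F)(F)F)C(F)(F)F
Why: Enol triflate formation should give a single alkenyl triflate because the ketone can enolize only towards C5, and the triflate also masks the ketone against the next reduction.

Step 5
Reactants: 6 ethyl (2E)-5-[(1S,6R)-1,6-dimethyl-2-{[(trifluoromethyl)sulfonyl]oxy}cyclohex-2-en-1-yl]-3-methylpent-2-enoate
Product: 7 (5R,6S)-6-[(3E)-5-hydroxy-3-methylpent-3-en-1-yl]-5,6-dimethylcyclohex-1-en-1-yl trifluoromethanesulfonate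
Conditions: DIBAL-H (2.5 equiv), CH2Cl2, −78 °C; Rochelle salt work-up
Reagents that add atoms: none
Why: 1,2-Reduction of the conjugated ester by the aluminium hydride at low temperature should give the allylic alcohol while the alkenyl triflate stays inert.

Step 6
Reactants: 7 (5R,6S)-6-[(3E)-5-hydroxy-3-methylpent-3-en-1-yl]-5,6-dimethylcyclohex-1-en-1-yl trifluoromethanesulfonate
Product: 8 (5R,6S)-6-{(3E)-5-[(tert-butyldimethylsilyl)oxy]-3-methylpent-3-en-1-yl}-5,6-dimethylcyclohex-1-en-1-yl trifluoromethanesulfonate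
Conditions: TBSCl, imidazole, DMF, rt
Reagents that add atoms: tert-butyl(chloro)dimethylsilane, CC(C)(C)[Si](C)(C)Cl
Why: Imidazole-promoted silylation of the primary alcohol should protect it against the strongly basic enolization that follows.

Step 7
Reactants: 8 (5R,6S)-6-{(3E)-5-[(tert-butyldimethylsilyl)oxy]-3-methylpent-3-en-1-yl}-5,6-dimethylcyclohex-1-en-1-yl trifluoromethanesulfonate
Product: 10 1-[(5R,6S)-6-{(3E)-5-[(tert-butyldimethylsilyl)oxy]-3-methylpent-3-en-1-yl}-5,6-dimethylcyclohex-1-en-1-yl]ethan-1-one, via ethoxy diene 9 (not isolated)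
Conditions: tributyl(1-ethoxyvinyl)stannane, Pd(PPh3)4 (5 mol%), LiCl, THF, 65 °C; then aq. oxalic acid, THF, 0 °C
Reagents that add atoms: tributyl(1-ethoxyvinyl)stannane, CCOC(=C)[Sn](CCCC)(CCCC)CCCC; water, O
Why: Stille coupling of the alkenyl triflate with the acyl-anion equivalent, followed by mild hydrolysis of the enol ether, should install the acetyl group and leave the silyl ether untouched.

Step 8
Reactants: 10 1-[(5R,6S)-6-{(3E)-5-[(tert-butyldimethylsilyl)oxy]-3-methylpent-3-en-1-yl}-5,6-dimethylcyclohex-1-en-1-yl]ethan-1-one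
Product: 11 (1S)-1-[(5R,6S)-6-{(3E)-5-[(tert-butyldimethylsilyl)oxy]-3-methylpent-3-en-1-yl}-5,6-dimethylcyclohex-1-en-1-yl]ethan-1-ol
Conditions: (R)-2-methyl-CBS-oxazaborolidine (20 mol%), catecholborane, toluene, −78 °C
Reagents that add atoms: none
Why: In this Corey–Bakshi–Shibata reduction the oxazaborolidine should deliver hydride to one face of the enone carbonyl (alkenyl group as the large substituent) and set the S carbinol centre by catalyst control, so that any minor ring-B enantiomer ends up as a separable diastereomer.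

Step 9
Reactants: 11 (1S)-1-[(5R,6S)-6-{(3E)-5-[(tert-butyldimethylsilyl)oxy]-3-methylpent-3-en-1-yl}-5,6-dimethylcyclohex-1-en-1-yl]ethan-1-ol; 12 2-methylhex-5-enoic acid (racemic)
Product: 13 (1S)-1-[(5R,6S)-6-{(3E)-5-[(tert-butyldimethylsilyl)oxy]-3-methylpent-3-en-1-yl}-5,6-dimethylcyclohex-1-en-1-yl]ethyl (2RS)-2-methylhex-5-enoate
Conditions: DCC, DMAP (cat.), CH2Cl2, 0 °C → rt
Reagents that add atoms: none
Why: Steglich esterification should join the two fragments through the carbinol oxygen without touching a stereocenter, and the racemic α-carbon of the acid is planarized in the next step.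

Step 10
Reactants: 13 (1S)-1-[(5R,6S)-6-{(3E)-5-[(tert-butyldimethylsilyl)oxy]-3-methylpent-3-en-1-yl}-5,6-dimethylcyclohex-1-en-1-yl]ethyl (2RS)-2-methylhex-5-enoate
Product: 16 (1S,5S,6R,8aS)-5-{(3E)-5-[(tert-butyldimethylsilyl)oxy]-3-methylpent-3-en-1-yl}-1,5,6-trimethyl-1,2,3,5,6,7,8,8a-octahydronaphthalene-1-carboxylic acid, via silyl ketene acetal 14 (not isolated), via rearranged silyl ester 15 (not isolated)
Conditions: LDA, Me3SiCl, THF, −78 → 60 °C; solvent switch to toluene; second-generation Hoveyda–Grubbs catalyst (10 mol%), 80 °C; aq. NH4Cl work-up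
Reagents that add atoms: none
Why: LDA and Me3SiCl should convert the ester into silyl ketene acetal 14, which undergoes Ireland–Claisen [3,3] rearrangement through a chair transition state to form C4–C5 and to move the ring-B double bond into an exocyclic ethylidene (15); the ruthenium alkylidene then loads on the terminal vinyl group and closes onto that ethylidene, creating C1=C10 and releasing propene. The closest known reaction types are the Ireland–Claisen rearrangement of allylic esters of α-branched acids and the ring-closing metathesis of a 1,7-diene to a trisubstituted cyclohexene, run here as a one-pot sequence. Ring A is closed by ring-closing metathesis (six-membered ring from a terminal alkene and a trisubstituted alkene). C5 is controlled by the S carbinol centre: allylic strain with quaternary C9 holds the carbinol hydrogen in the alkene plane, so the C–O bond breaks and C4 bonds suprafacially on the ring-B face that carries the C8 and C9 methyl groups, which places H-5 cis to the C9 side chain. C4 is controlled by the enolate geometry: kinetic enolization in THF should put the larger butenyl group cis to the alkoxy oxygen (methyl cis to OSiMe3, E acetal), and the chair then places the carboxyl group cis to H-5. The step needs this enolate geometry, which rests only on the cyclic deprotonation transition state and is its weak point, and chemoselective metathesis, which rests on the low reactivity of the trisubstituted side-chain alkene.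

Step 11
Reactants: 16 (1S,5S,6R,8aS)-5-{(3E)-5-[(tert-butyldimethylsilyl)oxy]-3-methylpent-3-en-1-yl}-1,5,6-trimethyl-1,2,3,5,6,7,8,8a-octahydronaphthalene-1-carboxylic acid
Product: 17 methyl (1S,5S,6R,8aS)-5-{(3E)-5-[(tert-butyldimethylsilyl)oxy]-3-methylpent-3-en-1-yl}-1,5,6-trimethyl-1,2,3,5,6,7,8,8a-octahydronaphthalene-1-carboxylate
Conditions: MeI, K2CO3, DMF, rt
Reagents that add atoms: iodomethane, CI
Why: SN2 O-alkylation of the hindered carboxylate should give the methyl ester without affecting the quaternary centre.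

Step 12
Reactants: 17 methyl (1S,5S,6R,8aS)-5-{(3E)-5-[(tert-butyldimethylsilyl)oxy]-3-methylpent-3-en-1-yl}-1,5,6-trimethyl-1,2,3,5,6,7,8,8a-octahydronaphthalene-1-carboxylate
Product: 19 methyl (1S,5S,6R,8aS)-5-[(3E)-5-(acetyloxy)-3-methylpent-3-en-1-yl]-1,5,6-trimethyl-1,2,3,5,6,7,8,8a-octahydronaphthalene-1-carboxylate, via allylic alcohol 18 (not isolated)
Conditions: Bu4NF, THF, 0 °C → rt; then Ac2O, pyridine, DMAP (cat.)
Reagents that add atoms: acetic anhydride, CC(=O)OC(C)=O
Why: Fluoride-mediated desilylation should free the primary allylic alcohol, which is acetylated in the same flask by DMAP-catalysed acyl transfer to give the target.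

Compound list
1 | 2-methylcyclohex-2-en-1-one | CC1=CCCCC1=O | starting material
2 | dimethylaluminium (3R)-2,3-dimethylcyclohex-1-en-1-olate | C[Al](C)OC1=C(C)[C@H](C)CCC1 | intermediate
3 | trimethyl{[(3R)-2,3-dimethylcyclohex-1-en-1-yl]oxy}silane | C[Si](C)(C)OC1=C(C)[C@H](C)CCC1 | intermediate
4 | (2S,3R)-2,3-dimethyl-2-(3-oxobutyl)cyclohexan-1-one | O=C1CCC[C@@H](C)[C@]1(C)CCC(C)=O | intermediate
5 | ethyl (2E)-5-[(1S,2R)-1,2-dimethyl-6-oxocyclohexyl]-3-methylpent-2-enoate | O=C1CCC[C@@H](C)[C@]1(C)CC/C(C)=C/C(=O)OCC | intermediate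
6 | ethyl (2E)-5-[(1S,6R)-1,6-dimethyl-2-{[(trifluoromethyl)sulfonyl]oxy}cyclohex-2-en-1-yl]-3-methylpent-2-enoate | O=S(=O)(OC1=CCC[C@@H](C)[C@]1(C)CC/C(C)=C/C(=O)OCC)C(F)(F)F | intermediate
7 | (5R,6S)-6-[(3E)-5-hydroxy-3-methylpent-3-en-1-yl]-5,6-dimethylcyclohex-1-en-1-yl trifluoromethanesulfonate | O=S(=O)(OC1=CCC[C@@H](C)[C@]1(C)CC/C(C)=C/CO)C(F)(F)F | intermediate
8 | (5R,6S)-6-{(3E)-5-[(tert-butyldimethylsilyl)oxy]-3-methylpent-3-en-1-yl}-5,6-dimethylcyclohex-1-en-1-yl trifluoromethanesulfonate | O=S(=O)(OC1=CCC[C@@H](C)[C@]1(C)CC/C(C)=C/CO[Si](C)(C)C(C)(C)C)C(F)(F)F | intermediate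
9 | tert-butyl({(2E)-5-[(1S,6R)-2-(1-ethoxyethenyl)-1,6-dimethylcyclohex-2-en-1-yl]-3-methylpent-2-en-1-yl}oxy)dimethylsilane | CCOC(=C)C1=CCC[C@@H](C)[C@]1(C)CC/C(C)=C/CO[Si](C)(C)C(C)(C)C | intermediate
10 | 1-[(5R,6S)-6-{(3E)-5-[(tert-butyldimethylsilyl)oxy]-3-methylpent-3-en-1-yl}-5,6-dimethylcyclohex-1-en-1-yl]ethan-1-one | CC(=O)C1=CCC[C@@H](C)[C@]1(C)CC/C(C)=C/CO[Si](C)(C)C(C)(C)C | intermediate
11 | (1S)-1-[(5R,6S)-6-{(3E)-5-[(tert-butyldimethylsilyl)oxy]-3-methylpent-3-en-1-yl}-5,6-dimethylcyclohex-1-en-1-yl]ethan-1-ol | C[C@H](O)C1=CCC[C@@H](C)[C@]1(C)CC/C(C)=C/CO[Si](C)(C)C(C)(C)C | intermediate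
12 | 2-methylhex-5-enoic acid (racemic) | C=CCCC(C)C(=O)O | starting material
13 | (1S)-1-[(5R,6S)-6-{(3E)-5-[(tert-butyldimethylsilyl)oxy]-3-methylpent-3-en-1-yl}-5,6-dimethylcyclohex-1-en-1-yl]ethyl (2RS)-2-methylhex-5-enoate | C=CCCC(C)C(=O)O[C@@H](C)C1=CCC[C@@H](C)[C@]1(C)CC/C(C)=C/CO[Si](C)(C)C(C)(C)C | intermediate
14 | (E)-O-trimethylsilyl ketene acetal of ester 13 (methyl cis to OSiMe3, butenyl cis to the carbinol oxygen) | C=CCC/C(C)=C(/O[Si](C)(C)C)O[C@@H](C)C1=CCC[C@@H](C)[C@]1(C)CC/C(C)=C/CO[Si](C)(C)C(C)(C)C | intermediate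
15 | trimethylsilyl (2S)-2-[(1S,2E,3S,4R)-3-{(3E)-5-[(tert-butyldimethylsilyl)oxy]-3-methylpent-3-en-1-yl}-2-ethylidene-3,4-dimethylcyclohexyl]-2-methylhex-5-enoate | C[Si](C)(C)OC(=O)[C@@](C)(CCC=C)[C@H]1CC[C@@H](C)[C@](C)(CC/C(C)=C/CO[Si](C)(C)C(C)(C)C)/C1=C/C | intermediate
16 | (1S,5S,6R,8aS)-5-{(3E)-5-[(tert-butyldimethylsilyl)oxy]-3-methylpent-3-en-1-yl}-1,5,6-trimethyl-1,2,3,5,6,7,8,8a-octahydronaphthalene-1-carboxylic acid | OC(=O)[C@@]1(C)CCC=C2[C@@H]1CC[C@@H](C)[C@]2(C)CC/C(C)=C/CO[Si](C)(C)C(C)(C)C | intermediate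
17 | methyl (1S,5S,6R,8aS)-5-{(3E)-5-[(tert-butyldimethylsilyl)oxy]-3-methylpent-3-en-1-yl}-1,5,6-trimethyl-1,2,3,5,6,7,8,8a-octahydronaphthalene-1-carboxylate | COC(=O)[C@@]1(C)CCC=C2[C@@H]1CC[C@@H](C)[C@]2(C)CC/C(C)=C/CO[Si](C)(C)C(C)(C)C | intermediate
18 | methyl (1S,5S,6R,8aS)-5-[(3E)-5-hydroxy-3-methylpent-3-en-1-yl]-1,5,6-trimethyl-1,2,3,5,6,7,8,8a-octahydronaphthalene-1-carboxylate | COC(=O)[C@@]1(C)CCC=C2[C@@H]1CC[C@@H](C)[C@]2(C)CC/C(C)=C/CO | intermediate
19 | methyl (1S,5S,6R,8aS)-5-[(3E)-5-(acetyloxy)-3-methylpent-3-en-1-yl]-1,5,6-trimethyl-1,2,3,5,6,7,8,8a-octahydronaphthalene-1-carboxylate | COC(=O)[C@@]1(C)CCC=C2[C@@H]1CC[C@@H](C)[C@]2(C)CC/C(C)=C/COC(C)=O | target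

Total step count: 12. Longest linear sequence: 12 steps (1 → 19).

Steps most likely to fail

Step 10. Enolization may not discriminate between the methyl and butenyl groups, which would erode the configuration at C4, and closure onto the congested ethylidene may be slower than intermolecular metathesis of the terminal alkene. The fallback replaces rearrangement and metathesis by a cycloaddition and sets out from 8. Stille coupling with tributyl(vinyl)stannane (Pd(PPh3)4, LiCl, THF, 65 °C) should give the diene tert-butyl({(2E)-5-[(1S,6R)-2-ethenyl-1,6-dimethylcyclohex-2-en-1-yl]-3-methylpent-2-en-1-yl}oxy)dimethylsilane F1. A Diels–Alder reaction of this diene with methyl methacrylate (Et2AlCl, CH2Cl2, −20 °C) should join C4–C5 and C2–C3 with the ester carbon next to the ring fusion and the α-methyl group endo. After separation from diastereomers this comes back to the route at 17.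

Step 2. Polymerisation of the enone and protodesilylation of 3 may outrun bond formation at the fully substituted carbon. The fallback replaces conjugate addition by alkylation and oxidation and sets out from 3. MeLi (THF, 0 °C) should give the enolate lithium (3R)-2,3-dimethylcyclohex-1-en-1-olate F2. Alkylation with 4-iodobut-1-ene (THF/DMPU, −20 °C → rt) should give the ketone (2S,3R)-2-(but-3-en-1-yl)-2,3-dimethylcyclohexan-1-one F3. Tsuji–Wacker oxidation (PdCl2, CuCl, O2, DMF/H2O) should then give the diketone, where the route is rejoined at 4.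

Step 7. Transmetalation at the hindered alkenyl triflate may be slow, so that reduction of the triflate or loss of the silyl ether during hydrolysis competes. The fallback replaces tin chemistry by a Heck vinylation and sets out from 8. Heck reaction with butyl vinyl ether (Pd(OAc)2, 1,3-bis(diphenylphosphino)propane, Et3N, DMSO, 80 °C) should give the branched dienyl ether tert-butyl({(2E)-5-[(1S,6R)-2-(1-butoxyethenyl)-1,6-dimethylcyclohex-2-en-1-yl]-3-methylpent-2-en-1-yl}oxy)dimethylsilane F4. Its hydrolysis (aq. oxalic acid, THF, 0 °C) comes back to the route at 10.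

Further compounds
F1 | step 10 | tert-butyl({(2E)-5-[(1S,6R)-2-ethenyl-1,6-dimethylcyclohex-2-en-1-yl]-3-methylpent-2-en-1-yl}oxy)dimethylsilane | C=CC1=CCC[C@@H](C)[C@]1(C)CC/C(C)=C/CO[Si](C)(C)C(C)(C)C
F2 | step 2 | lithium (3R)-2,3-dimethylcyclohex-1-en-1-olate | [Li]OC1=C(C)[C@H](C)CCC1
F3 | step 2 | (2S,3R)-2-(but-3-en-1-yl)-2,3-dimethylcyclohexan-1-one | O=C1CCC[C@@H](C)[C@]1(C)CCC=C
F4 | step 7 | tert-butyl({(2E)-5-[(1S,6R)-2-(1-butoxyethenyl)-1,6-dimethylcyclohex-2-en-1-yl]-3-methylpent-2-en-1-yl}oxy)dimethylsilane | CCCCOC(=C)C1=CCC[C@@H](C)[C@]1(C)CC/C(C)=C/CO[Si](C)(C)C(C)(C)C
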